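## Analysis of the target

CNP0018313.0 (32, C30H22O15) is a linear pentamer of five benzene rings (A to E) joined only through four diaryl ether oxygens and carrying eleven free phenolic hydroxyls. Ring A is a 3,5-dihydroxyphenoxy unit with oxygen at A1, A3 and A5 and hydrogen at A2, A4 and A6; the A5 oxygen bridges to B1. Rings B and D are 1,2,3,5-tetraoxygenated: the bridging oxygen at B1 (D1) lies between a hydroxyl at B2 (D2) and a second bridge at B6 (D6), with one more hydroxyl at B4 (D4). Ring C carries the bridge from B6 at C1 between hydroxyls at C2 and C6 and the bridge to D1 at C4; ring E is a 2,4,6-trihydroxyphenoxy group bound through E1 to the D6 oxygen. There is no stereocentre and the ether axes rotate freely, so the problem is purely regiochemical. The free polyphenol is easily oxidised, above all in base, and every ring C–H is flanked by two oxygen substituents, so no late electrophilic substitution or metalation can tell the positions apart; the position of every one of the fifteen oxygens has to be fixed by the building blocks and kept masked to the end. The difficulty lies in the four bridges, each of which has one carbon terminus (B1, C1, D1, E1) crowded by two ortho oxygens. The route rests on ring A: a benzene with O at A1, A3, A5 and H at A2, A4, A6 is what a 3-alkoxycyclobutenone and an ynol ether give on thermal union, so the crowded B1 oxygen can be carried in on an alkyne and ring A grown on it without any C–O coupling.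

## Retrosynthetic reasoning

32 ⇒ 31. The last operation is removal of all eleven O-alkyl groups of 31 (ten methyl, one ethyl) in one Lewis-acid dealkylation. The ethyl group follows from building ring A from 11 and can only be removed this way, so hydrogenolysable groups elsewhere would gain nothing. Benzyl ethers would even do harm in that step, because the benzylic electrophiles they release attack the electron-rich rings. Methyl ethers also allow most rings to be bought with their oxygens in place (1, 20, 23, 27).

31 ⇒ 19 + 30. The B6–O–C1 bridge is cut on the C1 side, giving phenol 19 (rings A and B) and aryl bromide 30 (rings C, D and E). This is the most convergent cut, and it uses the B6 oxygen as nucleophile, which is what ring B offers once its one temporary protecting group is gone. The bromine at C1 has to be present from the start of the ring C chemistry, since no late halogenation could single out C1. The forward reaction is an Ullmann ether coupling at a carbon flanked by two methoxy groups; it is the hardest C–O coupling of the route and the only one of its kind.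

19 ⇒ 18 ⇒ 17. The free B6 hydroxyl of 19 comes from the benzyl ether 18 by hydrogenolysis, a neutral unmasking that sets no carbon electrophile free next to five nucleophilic ring positions. 18 comes from 17 by methylation of the A1 hydroxyl, so that 19 has a single nucleophilic oxygen.

17 ⇒ 10 + 11 (key disconnection). Ring A is taken apart completely: the bonds A1–A6 and A4–A5 are cut, and A1–A2 becomes again a ring bond of a cyclobutenone. This leads to the aryl ethynyl ether 10, whose alkyne carbons are A5 and A6, and to 11, which supplies A1 to A4 with the ethoxy group on A3. Cutting here and not at the A5–O bond removes a C–O coupling in which the crowded B1 oxygen would be the nucleophile, needs no metal, and fixes the 1,3,5-pattern of ring A by mechanism. The forward reaction has to open 11 to ketene 12, add it to 10 in the right orientation and carry the adduct through to the phenol. Because 10 is the costly partner, 11 is taken in excess; the new phenol is then expected to be acylated by 12 to the ester 16, and a methanolysis in the same flask has to return 17.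

10 ⇒ 7 ⇒ 4 + 5. The O–C≡C unit of 10 is traced to the dichlorovinyl ether 7 (elimination and chlorine–lithium exchange with an organolithium base), and 7 to phenol 4 and 5, whose two carbons become A5 and A6. This two-step ethynylation of a phenol oxygen tolerates the two ortho substituents of 4.

4 ⇒ 2 ⇒ 1. The B1 hydroxyl of 4 is derived from a formyl group by Dakin-type oxidation of 2, and 2 from commercial 1 by benzylation. In 1 the oxygens of B2, B4 and B6 and the carbon that becomes B1 are already in place, and the only free hydroxyl is the one that must be told apart (B6).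

30 ⇒ 26 + 29, and 29 ⇒ 28 ⇒ 27. The C4–O–D1 bridge is cut on the C4 side to give phenol 26 (rings D and E) and dihalide 29. C4 has no ortho substituent, so the crowded D1 oxygen can serve as nucleophile in an Ullmann coupling, and the iodine at C4 reacts well ahead of the bromine at C1, which is kept for the later coupling. The iodine of 29 is placed by sterically controlled C–H borylation of 27 to 28 and iododeboronation.

26 ⇒ 24 ⇒ 22 + 23, and 22 ⇒ 20. The D1 hydroxyl comes from the formyl group of 24 by Dakin-type oxidation. The D6–O–E1 bridge is cut on the D6 side, so that the crowded E1 oxygen of 22 is the nucleophile and the fluorine of 23, activated by the ortho formyl group, is the leaving group in a nucleophilic aromatic substitution. The formyl group thus serves twice. 22 comes from 20 by the same oxidation.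

## Alternatives that were turned down

Alternative 1: Four late hydroxyls by C–H borylation and oxidation.
- Disconnection: the hydroxyls at A3, B4, D4 and E4 are removed, leading back to the heptamethyl ether A1 of a tetradeoxy pentamer.
- Forward key step: [Ir(OMe)(cod)]2 with dtbpy and B2pin2 borylates the four C–H bonds of A1 that have no ortho substituent, and NaBO3 oxidises the four C–B bonds in the same flask to the tetraphenol A2.
- For it: in each of rings A, B, D and E exactly one C–H has two hydrogen neighbours, so steric control picks the right four positions. The rings of A1 are less electron-rich, and four oxygens enter in one operation.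
- Against it: A1 still contains all four bridges, including those at B1, C1, D1 and E1, so no coupling is saved. Four borylations must all go to completion on one molecule that has eleven other aromatic C–H bonds, each next to only one small oxygen substituent, so under- and over-borylated material is likely and hard to separate. A2 still needs seven methyl ethers cleaved.
- Comparison: it is stronger in the number of steps spent on introducing oxygen. The chosen route offers instead a fixed position for every oxygen from the building blocks and one bridge (A5–O–B1) made without any coupling.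

Alternative 2: Ring E from a pyrone by Claisen recyclisation.
- Disconnection: ring E is opened at E1–E2 and traced to the 6-(aryloxymethyl)-4-methoxy-2-pyrone A3, in which the ring D oxygen already sits on the future E1 carbon.
- Forward key step: Mg(OMe)2 in hot MeOH opens the lactone of A3, and the carbanion next to the aryloxy group attacks the ester carbonyl so formed; enolisation gives the 2-aryloxy-5-methoxyresorcinol A4.
- For it: ring E is built around a crowded bridging oxygen (E1), which the chosen strategy does not do for its own crowded carbon C1. A3 is a stable substrate and the conditions are simple.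
- Against it: the attacking anion is the less acidic one, since the methylene between ketone and enol ether is deprotonated first, so closure competes with cleavage and with aldol-type closures. A4 emerges with free hydroxyls, a methyl ether, a methoxymethyl ether and benzyl ethers, three kinds of protection to manage. Three bridges, among them B6–O–C1, remain.
- Comparison: it is stronger on substrate stability (no labile ynol ether, no heat-sensitive cyclobutenone). In the chosen route the E1 bridge is made with the E1 oxygen as nucleophile in an aromatic substitution, so the particular merit of A3 is not needed. The benzannulation in turn builds its ring without base and sets the three different oxygens of ring A in one step.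

Alternative 3: Ring B by malonate and acetonedicarboxylate double Claisen.
- Disconnection: ring B is cut at B2–B3 and B5–B6 into the aryloxymalonate A5 and diethyl 3-oxopentanedioate A6.
- Forward key step: with NaOEt in hot EtOH the two methylene carbons of A6 acylate the two ester carbonyls of A5; enolisation gives the phloroglucinol diester A7 with the ring A oxygen at B1.
- For it: cheap reagents and a classical condensation; the most crowded ring is made with its central oxygen in place. On cost and robustness of the reagents it is stronger than the chosen route.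
- Against it: the acidic C–H of A5 is deprotonated first, which makes its ester groups poor acceptors. A7 has three free hydroxyls, of which those at B2 and B6 are equivalent by symmetry but must meet different fates, so a statistical mono-functionalisation cannot be avoided. Two ester groups have to be removed, and the crowded coupling at C1 remains.
- Comparison: the chosen route marks the B6 oxygen with a benzyl ether from the first step and differentiates A1 and A3 (OH and OEt) by mechanism, so no desymmetrisation is needed. The price is a less robust key intermediate.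

Key step: step 5

Remark on the chemistry: compounds 1, 5, 11, 20, 23 and 27 are taken as purchased; equivalents and temperatures are planned values. The ester 16 is written as the product of O–H addition across the ketene C=C of 12 (the but-3-enoate); a shift of its double bond into conjugation would not change the outcome of step 5.

## Route

Step 1
Reactants: 1 2-hydroxy-4,6-dimethoxybenzaldehyde
Product: 2 2-(benzyloxy)-4,6-dimethoxybenzaldehyde
Conditions: BnBr, K2CO3, DMF, 60 °C
Reagents that add atoms: benzyl bromide, BrCc1ccccc1
Why: Williamson ether synthesis; the only free hydroxyl is the chelated one ortho to the formyl group, and carbonate in warm DMF should alkylate it cleanly. The benzyl ether marks the oxygen that becomes B6 and is the one group that hydrogenolysis removes later.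

Step 2
Reactants: 2 2-(benzyloxy)-4,6-dimethoxybenzaldehyde
Product: 4 2-(benzyloxy)-4,6-dimethoxyphenol, via formate ester 3 (not isolated)
Conditions: mCPBA, CH2Cl2, 0 °C → rt; aq. Na2SO3/NaHCO3 wash; then K2CO3 (cat.), MeOH, 0 °C, Ar
Reagents that add atoms: mCPBA (3-chloroperoxybenzoic acid), OOC(=O)c1cccc(Cl)c1
Why: Dakin-type Baeyer–Villiger oxidation; the aryl group with two ortho and one para alkoxy donors migrates in preference to hydride, and mild methanolysis opens the formate 3. The peracid is destroyed before the oxidation-prone phenol is set free.

Step 3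
Reactants: 4 2-(benzyloxy)-4,6-dimethoxyphenol; 5 trichloroethylene (1.5 equiv)
Product: 7 1-(benzyloxy)-2-{[(E)-1,2-dichloroethenyl]oxy}-3,5-dimethoxybenzene, via dichloroacetylene 6 (not isolated)
Conditions: K2CO3, DMF, 70 °C, Ar
Reagents that add atoms: none
Why: Base eliminates HCl from 5 to give 6, to which the phenoxide adds in anti fashion; this is the established route from phenols to aryl (E)-1,2-dichlorovinyl ethers. The small linear electrophile should tolerate the two ortho substituents of 4.

Step 4
Reactants: 7 1-(benzyloxy)-2-{[(E)-1,2-dichloroethenyl]oxy}-3,5-dimethoxybenzene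
Product: 10 1-(benzyloxy)-2-(ethynyloxy)-3,5-dimethoxybenzene, via chloroalkynyl ether 8 (not isolated), via lithium acetylide 9 (not isolated)
Conditions: n-BuLi (2.2 equiv), THF, −78 → −40 °C; then H2O, −78 → 0 °C; kept as a toluene solution
Reagents that add atoms: none
Why: Dichlorovinyl ether route to ynol ethers; the first equivalent of base eliminates HCl to the chloroalkyne 8, the second exchanges chlorine for lithium, and protonation of 9 gives the terminal aryl ethynyl ether. At −78 °C the benzyl ether and the ring C–H bonds should stay untouched.

Step 5
Reactants: 10 1-(benzyloxy)-2-(ethynyloxy)-3,5-dimethoxybenzene; 11 3-ethoxycyclobut-2-en-1-one (2.2 equiv)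
Product: 17 3-[2-(benzyloxy)-4,6-dimethoxyphenoxy]-5-ethoxyphenol, via vinylketene 12 (not isolated), via vinylcyclobutenone 13 (not isolated), via dienylketene 14 (not isolated), via cyclohexadienone 15 (not isolated), via aryl butenoate 16 (not isolated)
Conditions: toluene, 80 → 110 °C, sealed tube, Ar; then K2CO3, MeOH, rt, Ar
Reagents that add atoms: none
Why: Danheiser benzannulation, the known thermal reaction of cyclobutenones with alkoxy- and siloxyalkynes that gives resorcinol monoethers, is the closest precedent and the reaction type used. Heat opens 11 by four-electron electrocyclic cleavage of its C1–C4 bond to the vinylketene 12, whose ketene C=C adds to alkyne 10 in a [2+2] cycloaddition to give 13; four-electron opening of 13 gives the dienylketene 14, ring A closes by six-electron disrotatory electrocyclisation of 14 (ketene carbon onto the CH2 terminus) to the dienone 15, and 15 tautomerises to phenol 17. The net result is insertion of the two alkyne carbons into the C1–C2 bond of 11, with new bonds A1–A6 (ketene carbonyl carbon to alkyne CH) and A4–A5 (ketene alpha carbon to the aryloxy-bearing carbon). The selectivity needed is the orientation of the [2+2] step, and the ynol ether oxygen secures it: the CH carbon is the nucleophilic end and attacks the electrophilic ketene carbon, so the aryloxy group ends up meta to both the new hydroxyl and the ethoxy group, and A2, A4 and A6 carry hydrogen. The opening of 13 is reversible, so whichever way the ethoxyvinyl group first rotates, the (3E) isomer 14 that can cyclise is drained by the irreversible ring closure. No stereocentre remains; the one in 13 is transient. Because 11 is used in excess to offset ketene dimerisation, the phenol 17 first formed is expected to add to a second molecule of 12 and to rest as its ester 16. The closing carbonate methanolysis transfers that acyl group to methanol and returns 17 as the single phenolic product.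

Step 6
Reactants: 17 3-[2-(benzyloxy)-4,6-dimethoxyphenoxy]-5-ethoxyphenol
Product: 18 1-(benzyloxy)-2-(3-ethoxy-5-methoxyphenoxy)-3,5-dimethoxybenzene
Conditions: MeI, K2CO3, acetone, reflux
Reagents that add atoms: iodomethane, CI
Why: Williamson methylation of the only free phenol; it caps the A1 oxygen so that the later Ullmann coupling meets a single hydroxyl.

Step 7
Reactants: 18 1-(benzyloxy)-2-(3-ethoxy-5-methoxyphenoxy)-3,5-dimethoxybenzene
Product: 19 2-(3-ethoxy-5-methoxyphenoxy)-3,5-dimethoxyphenol
Conditions: H2 (1 atm), 10% Pd/C, EtOAc/MeOH, rt
Reagents that add atoms: none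
Why: Hydrogenolysis of the single benzyl ether; methyl, ethyl and diaryl ethers are inert, and no electrophilic fragment is released that could attack the electron-rich rings.

Step 8
Reactants: 20 2,4,6-trimethoxybenzaldehyde
Product: 22 2,4,6-trimethoxyphenol, via formate ester 21 (not isolated)
Conditions: mCPBA, CH2Cl2, 0 °C → rt; aq. Na2SO3/NaHCO3 wash; then K2CO3 (cat.), MeOH, 0 °C, Ar
Reagents that add atoms: mCPBA (3-chloroperoxybenzoic acid), OOC(=O)c1cccc(Cl)c1
Why: Dakin-type Baeyer–Villiger oxidation of an aldehyde whose aryl group has three alkoxy donors, followed by methanolysis of the formate 21; the same operation as step 2.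

Step 9
Reactants: 22 2,4,6-trimethoxyphenol; 23 2-fluoro-4,6-dimethoxybenzaldehyde
Product: 24 2,4-dimethoxy-6-(2,4,6-trimethoxyphenoxy)benzaldehyde
Conditions: Cs2CO3, DMSO, 120 °C, Ar
Reagents that add atoms: none
Why: Nucleophilic aromatic substitution through a Meisenheimer adduct; the fluorine is ortho to the formyl group and meta to both methoxy groups, so their donation does not reach the reacting carbon directly. The crowded E1 oxygen acts as the nucleophile, the polarity that tolerates two ortho substituents.

Step 10
Reactants: 24 2,4-dimethoxy-6-(2,4,6-trimethoxyphenoxy)benzaldehyde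
Product: 26 2,4-dimethoxy-6-(2,4,6-trimethoxyphenoxy)phenol, via formate ester 25 (not isolated)
Conditions: mCPBA, CH2Cl2, 0 °C; aq. Na2SO3/NaHCO3 wash; then K2CO3 (cat.), MeOH, 0 °C, Ar
Reagents that add atoms: mCPBA (3-chloroperoxybenzoic acid), OOC(=O)c1cccc(Cl)c1
Why: Dakin-type Baeyer–Villiger oxidation; the formyl group that activated the fluorine in step 9 now becomes the D1 hydroxyl. At 0 °C the peracid should attack the aldehyde well before it oxidises the methoxylated rings.

Step 11
Reactants: 27 2-bromo-1,3-dimethoxybenzene
Product: 28 2-(4-bromo-3,5-dimethoxyphenyl)-4,4,5,5-tetramethyl-1,3,2-dioxaborolane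
Conditions: [Ir(OMe)(cod)]2 (1.5 mol %), dtbpy (4,4'-di-tert-butyl-2,2'-bipyridine, 3 mol %), B2pin2 (0.6 equiv), THF, 80 °C
Reagents that add atoms: bis(pinacolato)diboron, CC1(C)OB(OC1(C)C)B1OC(C)(C)C(C)(C)O1
Why: Iridium-catalysed C–H borylation under steric control; C5 is the only C–H of 27 without an ortho substituent, and aryl bromides are tolerated.

Step 12
Reactants: 28 2-(4-bromo-3,5-dimethoxyphenyl)-4,4,5,5-tetramethyl-1,3,2-dioxaborolane
Product: 29 2-bromo-5-iodo-1,3-dimethoxybenzene
Conditions: CuI (10 mol %), 1,10-phenanthroline (20 mol %), KI (1.5 equiv), MeOH/H2O, air, 80 °C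
Reagents that add atoms: potassium iodide, [K+].[I-]
Why: Copper-mediated oxidative iododeboronation of an arylboronate; ipso substitution at boron puts iodine on the later C4 and leaves the crowded bromide alone.

Step 13
Reactants: 26 2,4-dimethoxy-6-(2,4,6-trimethoxyphenoxy)phenol; 29 2-bromo-5-iodo-1,3-dimethoxybenzene
Product: 30 2-bromo-5-[2,4-dimethoxy-6-(2,4,6-trimethoxyphenoxy)phenoxy]-1,3-dimethoxybenzene
Conditions: CuI (10 mol %), picolinic acid (20 mol %), K3PO4, DMSO, 80 °C, Ar
Reagents that add atoms: none
Why: Ullmann-type diaryl ether coupling; the unhindered aryl iodide should react well below the temperature at which the bromide between two methoxy groups does. 2,6-Disubstituted phenols are competent nucleophiles with this ligand.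

Step 14
Reactants: 19 2-(3-ethoxy-5-methoxyphenoxy)-3,5-dimethoxyphenol (1.5 equiv); 30 2-bromo-5-[2,4-dimethoxy-6-(2,4,6-trimethoxyphenoxy)phenoxy]-1,3-dimethoxybenzene
Product: 31 1-{4-[2,4-dimethoxy-6-(2,4,6-trimethoxyphenoxy)phenoxy]-2,6-dimethoxyphenoxy}-2-(3-ethoxy-5-methoxyphenoxy)-3,5-dimethoxybenzene
Conditions: CuCl (50 mol %), 2,2,6,6-tetramethylheptane-3,5-dione (1 equiv), Cs2CO3, NMP, 120 °C, Ar
Reagents that add atoms: none
Why: Ullmann ether coupling of a phenol with a 2,6-dimethoxyaryl bromide, the coupling type by which methyl ethers of oligomeric phenyl ethers of this class are classically assembled. The diketone ligand accelerates electron-rich bromides, and the smaller partner 19 is used in excess.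

Step 15
Reactants: 31 1-{4-[2,4-dimethoxy-6-(2,4,6-trimethoxyphenoxy)phenoxy]-2,6-dimethoxyphenoxy}-2-(3-ethoxy-5-methoxyphenoxy)-3,5-dimethoxybenzene
Product: 32 5-(2-{4-[2,4-dihydroxy-6-(2,4,6-trihydroxyphenoxy)phenoxy]-2,6-dihydroxyphenoxy}-4,6-dihydroxyphenoxy)benzene-1,3-diol (CNP0018313.0)
Conditions: BBr3 (ca. 35 equiv), CH2Cl2, −78 °C → rt; then H2O, 0 °C; reversed-phase chromatography with acidic eluent, Ar
Reagents that add atoms: none
Why: Lewis-acid dealkylation; each alkyl ether oxygen binds boron and bromide attacks the methyl or ethyl carbon, while the diaryl ether oxygens have no such carbon and should survive. The alkyl bromides formed are volatile and do not alkylate the rings.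

## Compound list

1 | 2-hydroxy-4,6-dimethoxybenzaldehyde | O=Cc1c(O)cc(OC)cc1OC | starting material
2 | 2-(benzyloxy)-4,6-dimethoxybenzaldehyde | O=Cc1c(OCc2ccccc2)cc(OC)cc1OC | intermediate
3 | 2-(benzyloxy)-4,6-dimethoxyphenyl formate | O=COc1c(OCc2ccccc2)cc(OC)cc1OC | intermediate
4 | 2-(benzyloxy)-4,6-dimethoxyphenol | Oc1c(OCc2ccccc2)cc(OC)cc1OC | intermediate
5 | trichloroethylene | ClC=C(Cl)Cl | starting material
6 | dichloroacetylene | ClC#CCl | intermediate
7 | 1-(benzyloxy)-2-{[(E)-1,2-dichloroethenyl]oxy}-3,5-dimethoxybenzene | Cl/C=C(/Cl)Oc1c(OCc2ccccc2)cc(OC)cc1OC | intermediate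
8 | 1-(benzyloxy)-2-[(chloroethynyl)oxy]-3,5-dimethoxybenzene | ClC#COc1c(OCc2ccccc2)cc(OC)cc1OC | intermediate
9 | lithium [2-(benzyloxy)-4,6-dimethoxyphenoxy]ethynide | [Li]C#COc1c(OCc2ccccc2)cc(OC)cc1OC | intermediate
10 | 1-(benzyloxy)-2-(ethynyloxy)-3,5-dimethoxybenzene | C#COc1c(OCc2ccccc2)cc(OC)cc1OC | intermediate
11 | 3-ethoxycyclobut-2-en-1-one | CCOC1=CC(=O)C1 | starting material
12 | 3-ethoxybuta-1,3-dien-1-one | CCOC(=C)C=C=O | intermediate
13 | 3-[2-(benzyloxy)-4,6-dimethoxyphenoxy]-4-(1-ethoxyethenyl)cyclobut-2-en-1-one (racemic, transient) | CCOC(=C)C1C(=O)C=C1Oc1c(OCc2ccccc2)cc(OC)cc1OC | intermediate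
14 | (3E)-3-[2-(benzyloxy)-4,6-dimethoxyphenoxy]-5-ethoxyhexa-1,3,5-trien-1-one | O=C=C/C(Oc1c(OCc2ccccc2)cc(OC)cc1OC)=C\C(OCC)=C | intermediate
15 | 3-[2-(benzyloxy)-4,6-dimethoxyphenoxy]-5-ethoxycyclohexa-2,4-dien-1-one | CCOC1=CC(Oc2c(OCc3ccccc3)cc(OC)cc2OC)=CC(=O)C1 | intermediate
16 | 3-[2-(benzyloxy)-4,6-dimethoxyphenoxy]-5-ethoxyphenyl 3-ethoxybut-3-enoate | C=C(OCC)CC(=O)Oc1cc(OCC)cc(Oc2c(OCc3ccccc3)cc(OC)cc2OC)c1 | intermediate
17 | 3-[2-(benzyloxy)-4,6-dimethoxyphenoxy]-5-ethoxyphenol | CCOc1cc(O)cc(Oc2c(OCc3ccccc3)cc(OC)cc2OC)c1 | intermediate
18 | 1-(benzyloxy)-2-(3-ethoxy-5-methoxyphenoxy)-3,5-dimethoxybenzene | CCOc1cc(OC)cc(Oc2c(OCc3ccccc3)cc(OC)cc2OC)c1 | intermediate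
19 | 2-(3-ethoxy-5-methoxyphenoxy)-3,5-dimethoxyphenol | CCOc1cc(OC)cc(Oc2c(O)cc(OC)cc2OC)c1 | intermediate
20 | 2,4,6-trimethoxybenzaldehyde | COc1cc(OC)c(C=O)c(OC)c1 | starting material
21 | 2,4,6-trimethoxyphenyl formate | COc1cc(OC)c(OC=O)c(OC)c1 | intermediate
22 | 2,4,6-trimethoxyphenol | COc1cc(OC)c(O)c(OC)c1 | intermediate
23 | 2-fluoro-4,6-dimethoxybenzaldehyde | O=Cc1c(F)cc(OC)cc1OC | starting material
24 | 2,4-dimethoxy-6-(2,4,6-trimethoxyphenoxy)benzaldehyde | O=Cc1c(OC)cc(OC)cc1Oc1c(OC)cc(OC)cc1OC | intermediate
25 | 2,4-dimethoxy-6-(2,4,6-trimethoxyphenoxy)phenyl formate | O=COc1c(OC)cc(OC)cc1Oc1c(OC)cc(OC)cc1OC | intermediate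
26 | 2,4-dimethoxy-6-(2,4,6-trimethoxyphenoxy)phenol | Oc1c(OC)cc(OC)cc1Oc1c(OC)cc(OC)cc1OC | intermediate
27 | 2-bromo-1,3-dimethoxybenzene | COc1cccc(OC)c1Br | starting material
28 | 2-(4-bromo-3,5-dimethoxyphenyl)-4,4,5,5-tetramethyl-1,3,2-dioxaborolane | COc1cc(B2OC(C)(C)C(C)(C)O2)cc(OC)c1Br | intermediate
29 | 2-bromo-5-iodo-1,3-dimethoxybenzene | COc1cc(I)cc(OC)c1Br | intermediate
30 | 2-bromo-5-[2,4-dimethoxy-6-(2,4,6-trimethoxyphenoxy)phenoxy]-1,3-dimethoxybenzene | COc1cc(Oc2c(OC)cc(OC)cc2Oc2c(OC)cc(OC)cc2OC)cc(OC)c1Br | intermediate
31 | 1-{4-[2,4-dimethoxy-6-(2,4,6-trimethoxyphenoxy)phenoxy]-2,6-dimethoxyphenoxy}-2-(3-ethoxy-5-methoxyphenoxy)-3,5-dimethoxybenzene | CCOc1cc(OC)cc(Oc2c(OC)cc(OC)cc2Oc2c(OC)cc(Oc3c(OC)cc(OC)cc3Oc3c(OC)cc(OC)cc3OC)cc2OC)c1 | intermediate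
32 | 5-(2-{4-[2,4-dihydroxy-6-(2,4,6-trihydroxyphenoxy)phenoxy]-2,6-dihydroxyphenoxy}-4,6-dihydroxyphenoxy)benzene-1,3-diol (CNP0018313.0) | Oc1cc(O)cc(Oc2c(O)cc(O)cc2Oc2c(O)cc(Oc3c(O)cc(O)cc3Oc3c(O)cc(O)cc3O)cc2O)c1 | target

## Step count and least certain steps

Total step count: 15. Longest linear sequence: 9 steps (steps 1 to 7, then 14 and 15).

Step 5 (key step).
- What may go wrong: the alkyne and the ketene are consumed by paths other than their union. The terminal aryl ethynyl ether 10 can oligomerise on heating. The ring opening of 11 may be slow, because the ethoxy group stabilises the enone by conjugation, and the ketene 12 is then less electrophilic and may dimerise. The aryloxy alkyne is also a weaker nucleophile than an alkoxy alkyne. Uneven acylation of the new phenol is not a concern, since the methanolysis converges on 17.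
- Fallback: ring A is attached by a copper coupling in which the crowded B1 oxygen is the nucleophile and the halide is unhindered. 3-Bromo-5-methoxyphenol F1 is ethylated (EtI, K2CO3, DMF) to 1-bromo-3-ethoxy-5-methoxybenzene F2. The fallback sets out from phenol 4, which is coupled with F2 (CuI, picolinic acid, K3PO4, DMSO, 100 °C) and comes back to the route at 18.

Step 14.
- What may go wrong: slow activation of the bromide flanked by two methoxy groups, so that hydrodebromination of 30 and oxidative decay of the phenoxide of 19 outrun the coupling.
- Fallback: the order of the two couplings at ring C is inverted, so that the crowded carbon carries iodine on a small molecule that can be used in excess. 4-Bromo-2,6-dimethoxyaniline F3 is diazotised (NaNO2, TsOH, MeCN/H2O) to 4-bromo-2,6-dimethoxybenzenediazonium 4-methylbenzenesulfonate F4, which KI converts into 5-bromo-2-iodo-1,3-dimethoxybenzene F5. The fallback sets out from 19, which is coupled at the iodide of F5 (CuI, picolinic acid, K3PO4, DMSO, 90 °C) to give 5-bromo-2-[2-(3-ethoxy-5-methoxyphenoxy)-3,5-dimethoxyphenoxy]-1,3-dimethoxybenzene F6. The now unhindered bromide of F6 is coupled with phenol 26 under the same catalyst at 100 °C, and the route is rejoined at 31.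

Step 4.
- What may go wrong: loss of the terminal ynol ether by oligomerisation or hydration during work-up and concentration; competing ring lithiation if the temperature rises.
- Fallback: the alkyne is carried in a capped, storable form. The fallback sets out from acetylide 9, which is quenched with Me3SiCl instead of water to give {[2-(benzyloxy)-4,6-dimethoxyphenoxy]ethynyl}trimethylsilane F7. F7 can be purified and kept. Bu4NF in wet THF at −20 °C releases the alkyne immediately before step 5, and the route is rejoined at 10.

Step 9.
- What may go wrong: sluggish substitution, because the formyl group of 23 is conjugated with an ortho and a para methoxy group and activates the fluorine only weakly. At the temperature then needed the phenoxide of 22 may be oxidised or lose a methyl group.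
- Fallback: a more strongly activated electrophile is used and the missing methoxy group is introduced afterwards. The fallback sets out from 22, which reacts with 2,6-difluoro-4-methoxybenzaldehyde F8 (Cs2CO3, DMSO, 80 °C) to give 2-fluoro-4-methoxy-6-(2,4,6-trimethoxyphenoxy)benzaldehyde F9. NaOMe in MeOH then displaces the remaining ortho fluorine, and the route is rejoined at 24.

Step 15.
- What may go wrong: incomplete cleavage of eleven ethers (the ethyl ether being the slowest), which leaves partial ethers, and oxidative loss of the free polyphenol during isolation.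
- Fallback: the polyphenol is derivatised, purified and released. The fallback sets out from 31, which is treated with BBr3 as before, but the crude product is acetylated (Ac2O, pyridine) to the undecaacetate of 32 F10. F10 is stable to air and silica, and partly alkylated material can be separated from it and resubmitted. Transesterification (NaOMe cat., degassed MeOH, then acidic resin) brings the route back at 32.

## Further compounds

F1 | step 5 | 3-bromo-5-methoxyphenol | COc1cc(O)cc(Br)c1
F2 | step 5 | 1-bromo-3-ethoxy-5-methoxybenzene | CCOc1cc(Br)cc(OC)c1
F3 | step 14 | 4-bromo-2,6-dimethoxyaniline | COc1cc(Br)cc(OC)c1N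
F4 | step 14 | 4-bromo-2,6-dimethoxybenzenediazonium 4-methylbenzenesulfonate | COc1cc(Br)cc(OC)c1[N+]#N.Cc1ccc(cc1)S(=O)(=O)[O-]
F5 | step 14 | 5-bromo-2-iodo-1,3-dimethoxybenzene | COc1cc(Br)cc(OC)c1I
F6 | step 14 | 5-bromo-2-[2-(3-ethoxy-5-methoxyphenoxy)-3,5-dimethoxyphenoxy]-1,3-dimethoxybenzene | CCOc1cc(OC)cc(Oc2c(OC)cc(OC)cc2Oc2c(OC)cc(Br)cc2OC)c1
F7 | step 4 | {[2-(benzyloxy)-4,6-dimethoxyphenoxy]ethynyl}trimethylsilane | C[Si](C)(C)C#COc1c(OCc2ccccc2)cc(OC)cc1OC
F8 | step 9 | 2,6-difluoro-4-methoxybenzaldehyde | COc1cc(F)c(C=O)c(F)c1
F9 | step 9 | 2-fluoro-4-methoxy-6-(2,4,6-trimethoxyphenoxy)benzaldehyde | COc1cc(F)c(C=O)c(Oc2c(OC)cc(OC)cc2OC)c1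
F10 | step 15 | undecaacetate of 32 | CC(=O)Oc1cc(OC(C)=O)cc(Oc2c(OC(C)=O)cc(OC(C)=O)cc2Oc2c(OC(C)=O)cc(Oc3c(OC(C)=O)cc(OC(C)=O)cc3Oc3c(OC(C)=O)cc(OC(C)=O)cc3OC(C)=O)cc2OC(C)=O)c1
A1 | alternative 1 | heptamethyl ether of the tetradeoxy pentamer (no oxygen at A3, B4, D4 and E4) | COc1cccc(Oc2c(OC)cccc2Oc2c(OC)cc(Oc3c(OC)cccc3Oc3c(OC)cccc3OC)cc2OC)c1
A2 | alternative 1 | heptamethyl ether of the target with free hydroxyls at A3, B4, D4 and E4 | COc1cc(O)cc(Oc2c(OC)cc(O)cc2Oc2c(OC)cc(Oc3c(OC)cc(O)cc3Oc3c(OC)cc(O)cc3OC)cc2OC)c1
A3 | alternative 2 | 6-{[3,5-bis(benzyloxy)-2-(methoxymethoxy)phenoxy]methyl}-4-methoxy-2H-pyran-2-one | COC1=CC(=O)OC(COc2cc(OCc3ccccc3)cc(OCc3ccccc3)c2OCOC)=C1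
A4 | alternative 2 | 2-[3,5-bis(benzyloxy)-2-(methoxymethoxy)phenoxy]-5-methoxybenzene-1,3-diol | COc1cc(O)c(Oc2cc(OCc3ccccc3)cc(OCc3ccccc3)c2OCOC)c(O)c1
A5 | alternative 3 | diethyl 2-[3,5-bis(benzyloxy)phenoxy]propanedioate | CCOC(=O)C(Oc1cc(OCc2ccccc2)cc(OCc2ccccc2)c1)C(=O)OCC
A6 | alternative 3 | diethyl 3-oxopentanedioate | CCOC(=O)CC(=O)CC(=O)OCC
A7 | alternative 3 | diethyl 5-[3,5-bis(benzyloxy)phenoxy]-2,4,6-trihydroxybenzene-1,3-dicarboxylate | CCOC(=O)c1c(O)c(C(=O)OCC)c(O)c(Oc2cc(OCc3ccccc3)cc(OCc3ccccc3)c2)c1O
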